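Plan (azulene numbering: C1–C3 and C3a/C8a form the five-membered ring, C4–C8 with C3a/C8a the seven-membered ring)
Cuts: the ester C–O bond; then the C4 carbinol with its C6=C7 alkene back to a C4 ketone conjugated with C5=C6; then the C3–OH bond back to a C2=C3 cyclopentene; then C1–C2 and C3–C3a together in a (3+2) sense, which leaves a cyclopropane across C3a–C8a–C1 and 3-methylbut-1-yne.
Forward: the seven-membered ring is bought as 3-methylcyclohept-2-enone; a cyclopropane is fused onto it; the second enone arm with the C6 methyl is installed; the five-membered ring is closed last by the (3+2) event.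
Enabling feature: the ring-fusion bond C3a–C8a lies α,β to the C4 oxygen. With C4 as a ketone, a cyclopropane spanning C3a, C8a and the future C1 can be opened by one electron, so that C1 leaves as a radical beside the quaternary C8a and C3a becomes an enolate carbon; this three-carbon unit takes up the two alkyne carbons C2 and C3, the latter carrying the isopropyl group.
Stereochemistry: one carbinol centre is set by catalytic CBS reduction and relayed by hydroxyl-directed cyclopropanation to the quaternary C8a. C3a (enolate protonation), C3 (epoxidation, hydride opening) and C4 (hydride reduction) are then each set by attack on the face opposite the angular methyl.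

Key step: step 5

Assumption: the target is read as the (3S,3aS,4R,8aR) isomer (angular methyl, isopropyl and ester oxygen on one face; tertiary hydroxyl and ring-fusion hydrogen on the other; trans-fused), and compounds 1, 8 and 19 are taken as purchasable.

Step 1
Reactants: 1 3-methylcyclohept-2-en-1-one
Product: 2 (S)-3-methylcyclohept-2-en-1-ol
Conditions: (R)-1-methyl-3,3-diphenyl-tetrahydro-1H,3H-pyrrolo[1,2-c][1,3,2]oxazaborole ((R)-Me-CBS, 10 mol%), BH3·SMe2, THF, −20 °C; MeOH quench
Reagents that add atoms: none
Why: Corey–Bakshi–Shibata reduction of a cyclic enone, with the alkenyl arm acting as the large substituent, should deliver hydride to one carbonyl face and so set the only catalyst-controlled stereocentre of the route.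

Step 2
Reactants: 2 (S)-3-methylcyclohept-2-en-1-ol
Product: 3 (1R,2S,7S)-7-methylbicyclo[5.1.0]octan-2-ol
Conditions: Et2Zn, CH2I2, CH2Cl2, 0 °C
Reagents that add atoms: diiodomethane, ICI
Why: Hydroxyl-directed Simmons–Smith cyclopropanation (Furukawa variant) of a cyclic allylic alcohol delivers the methylene syn to the zinc alkoxide, so the carbinol centre fixes both cyclopropane carbons, one of them the future quaternary C8a.

Step 3
Reactants: 3 (1R,2S,7S)-7-methylbicyclo[5.1.0]octan-2-ol
Product: 5 (1R,7S)-7-methylbicyclo[5.1.0]oct-3-en-2-one, via saturated cyclopropyl ketone 4 (not isolated)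
Conditions: IBX (2.5 equiv), DMSO, 25 °C then 70 °C
Reagents that add atoms: none
Why: IBX oxidises the alcohol and then dehydrogenates the ketone on its only methylene side (the other α-carbon is the cyclopropane CH and cannot become part of an enone), a known one-flask alcohol-to-enone sequence that leaves both cyclopropane stereocentres untouched.

Step 4
Reactants: 5 (1R,7S)-7-methylbicyclo[5.1.0]oct-3-en-2-one
Product: 7 (1R,7S)-4,7-dimethylbicyclo[5.1.0]oct-3-en-2-one, via silyl enol ether 6 (not isolated)
Conditions: Me2CuLi, TMSCl, THF, −78 °C; then Pd(OAc)2, MeCN, 25 °C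
Reagents that add atoms: lithium dimethylcuprate, [Li+].C[Cu-]C
Why: Cuprate conjugate addition to the β-unsubstituted enone with in-situ silylation, followed by Saegusa–Ito oxidation (divalent palladium, β-hydride elimination from the methyl-bearing carbon), should reinstall the enone now carrying the C6 methyl without creating a stereocentre in the product.

Step 5
Reactants: 7 (1R,7S)-4,7-dimethylbicyclo[5.1.0]oct-3-en-2-one; 8 3-methylbut-1-yne
Product: 9 cis-fused (3aS,8aS)-6,8a-dimethyl-3-(propan-2-yl)-3a,7,8,8a-tetrahydroazulen-4(1H)-one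
Conditions: SmI2 (20 mol%), Sm powder (20 mol%), 8 (5 equiv), THF, 55 °C, sealed tube
Reagents that add atoms: none
Why: Proposed new method: electron transfer from divalent samarium to the conjugated ketone of 7 gives a ketyl whose external cyclopropane bond (C1–C8 of the bicyclooctenone, the one that overlaps with the ketyl, not the ring-fusion bond) fragments to a samarium dienolate and a primary radical on the methylene at the quaternary carbon; this radical adds to the unsubstituted terminus of alkyne 8, the vinyl radical closes on the enolate carbon, and the new ketyl returns its electron to trivalent samarium so that the metal turns over. The closest known reaction type is the SmI2-catalysed radical-relay (3+2) cycloaddition of aryl and alkyl cyclopropyl ketones with alkynes; an alkenyl ketone fused in a bicyclo[5.1.0] frame combined with an aliphatic alkyne has not been shown. The five-membered ring closes by a 5-exo-trig attack of the vinyl radical on the exocyclic enolate carbon after the intermolecular addition. The quaternary stereocentre is carried over untouched from the cyclopropane, and the new ring-fusion CH should form cis to the angular methyl (cis-fused 9), which step 6 corrects. The step needs cleavage of the external rather than the ring-fusion cyclopropane bond, secured by orbital overlap in the rigid bicycle and by faster trapping of the primary radical, and head-to-tail addition to the alkyne, secured by attack at its unsubstituted carbon.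

Step 6
Reactants: 9 cis-fused (3aS,8aS)-6,8a-dimethyl-3-(propan-2-yl)-3a,7,8,8a-tetrahydroazulen-4(1H)-one
Product: 11 trans-fused (3aR,8aS)-6,8a-dimethyl-3-(propan-2-yl)-3a,7,8,8a-tetrahydroazulen-4(1H)-one, via lithium trienolate 10 (not isolated)
Conditions: LDA, THF, −78 °C; then AcOH, THF, −78 °C
Reagents that add atoms: none
Why: Deprotonation at the doubly activated ring-fusion CH (α to the ketone and allylic) and kinetic C-protonation of the cross-conjugated enolate at its α-carbon, on the face opposite the axial angular methyl, should invert C3a to the trans-fused ketone without moving either double bond.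

Step 7
Reactants: 11 trans-fused (3aR,8aS)-6,8a-dimethyl-3-(propan-2-yl)-3a,7,8,8a-tetrahydroazulen-4(1H)-one
Product: 12 2,3-epoxide of 11 with the oxygen on the face opposite the angular methyl
Conditions: mCPBA, NaHCO3, CH2Cl2, 0 °C
Reagents that add atoms: meta-chloroperoxybenzoic acid, OOC(=O)c1cccc(Cl)c1
Why: Prilezhaev epoxidation is chemoselective for the electron-rich trisubstituted cyclopentene over the enone and should occur anti to the angular methyl and to the allylic C4 substituent, which places oxygen on the future hydroxyl face of C3.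

Step 8
Reactants: 12 2,3-epoxide of 11
Product: 13 (3S,3aS,4R,8aS)-6,8a-dimethyl-3-(propan-2-yl)-1,2,3,3a,4,7,8,8a-octahydroazulene-3,4-diol
Conditions: LiAlH4, THF, 0 °C to 40 °C; aqueous NaOH work-up
Reagents that add atoms: none
Why: Hydride should open the trisubstituted epoxide in SN2 fashion at the secondary carbon C2, leaving the tertiary C3 alcohol with its configuration, and also reduce the enone carbonyl 1,2 to an allylic alcohol whose configuration is of no consequence.

Step 9
Reactants: 13 (3S,3aS,4R,8aS)-6,8a-dimethyl-3-(propan-2-yl)-1,2,3,3a,4,7,8,8a-octahydroazulene-3,4-diol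
Product: 14 (3S,3aR,8aS)-3-hydroxy-6,8a-dimethyl-3-(propan-2-yl)-2,3,3a,7,8,8a-hexahydroazulen-4(1H)-one
Conditions: MnO2, CH2Cl2, 25 °C
Reagents that add atoms: none
Why: Activated MnO2 oxidises only the allylic secondary alcohol back to the enone and, being neutral, should leave the tertiary alcohol and the epimerisable ring-fusion centre alone.

Step 10
Reactants: 14 (3S,3aR,8aS)-3-hydroxy-6,8a-dimethyl-3-(propan-2-yl)-2,3,3a,7,8,8a-hexahydroazulen-4(1H)-one
Product: 15 bis(trimethylsilyl) derivative of 14: C3 trimethylsilyl ether and C4 silyl dienol ether with C4=C5 and C6=C7 double bonds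
Conditions: TMSOTf, Et3N, CH2Cl2, 0 °C
Reagents that add atoms: trimethylsilyl trifluoromethanesulfonate, C[Si](C)(C)OS(=O)(=O)C(F)(F)F
Why: Soft enolisation of the enone, whose α′ CH (C3a) is buried between two fully substituted carbons, should take place at the ring γ-methylene C7 to give the linear endocyclic silyl dienol ether, while silylation of the tertiary alcohol protects it against retro-aldol cleavage.

Step 11
Reactants: 15 bis(trimethylsilyl) derivative of 14
Product: 18 (3S,3aS,4R,8aR)-6,8a-dimethyl-3-(propan-2-yl)-3-[(trimethylsilyl)oxy]-1,2,3,3a,4,5,8,8a-octahydroazulen-4-ol, via lithium dienolate 16 (not isolated), via deconjugated enone 17 (not isolated)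
Conditions: MeLi, THF, 0 °C; then AcOH, −78 °C; then NaBH4, CeCl3·7H2O, MeOH, −78 °C
Reagents that add atoms: none
Why: MeLi cleaves the enol silane to the linear lithium dienolate, kinetic protonation at its α-carbon C5 gives the β,γ-unsaturated ketone, and immediate Luche reduction on the face opposite the angular methyl and the C3 isopropyl group should set the C4 carbinol with oxygen cis to the angular methyl.

Step 12
Reactants: 18 (3S,3aS,4R,8aR)-6,8a-dimethyl-3-(propan-2-yl)-3-[(trimethylsilyl)oxy]-1,2,3,3a,4,5,8,8a-octahydroazulen-4-ol; 19 4-acetoxybenzoyl chloride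
Product: 20 (3S,3aS,4R,8aR)-6,8a-dimethyl-3-(propan-2-yl)-3-[(trimethylsilyl)oxy]-1,2,3,3a,4,5,8,8a-octahydroazulen-4-yl 4-(acetyloxy)benzoate
Conditions: Et3N, DMAP, CH2Cl2, 25 °C to 40 °C
Reagents that add atoms: none
Why: DMAP-catalysed acylation by the acid chloride can reach only the secondary alcohol, the tertiary oxygen being silylated, and forms the ester with retention at C4.

Step 13
Reactants: 20 (3S,3aS,4R,8aR)-6,8a-dimethyl-3-(propan-2-yl)-3-[(trimethylsilyl)oxy]-1,2,3,3a,4,5,8,8a-octahydroazulen-4-yl 4-(acetyloxy)benzoate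
Product: 21 (3S,3aS,4R,8aR)-3-hydroxy-6,8a-dimethyl-3-(propan-2-yl)-1,2,3,3a,4,5,8,8a-octahydroazulen-4-yl 4-hydroxybenzoate
Conditions: K2CO3, MeOH, 0 °C to 25 °C
Reagents that add atoms: none
Why: Methanolysis should cleave the phenyl acetate and the tertiary trimethylsilyl ether, while the hindered secondary benzoate, deactivated further once its phenol is a phenoxide, should persist.

Compound list
1 | 3-methylcyclohept-2-en-1-one | CC1=CC(=O)CCCC1 | starting material
2 | (S)-3-methylcyclohept-2-en-1-ol | CC1=C[C@@H](O)CCCC1 | intermediate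
3 | (1R,2S,7S)-7-methylbicyclo[5.1.0]octan-2-ol (hydroxyl cis to the cyclopropane methylene) | C1CC[C@H](O)[C@@H]2C[C@]2(C)C1 | intermediate
4 | (1R,7S)-7-methylbicyclo[5.1.0]octan-2-one | C1CCC(=O)[C@@H]2C[C@]2(C)C1 | intermediate
5 | (1R,7S)-7-methylbicyclo[5.1.0]oct-3-en-2-one | C1=CC(=O)[C@@H]2C[C@]2(C)CC1 | intermediate
6 | trimethyl{[(1R,7S)-4,7-dimethylbicyclo[5.1.0]oct-2-en-2-yl]oxy}silane (both C4 epimers) | CC1CC[C@@]2(C)C[C@H]2C(O[Si](C)(C)C)=C1 | intermediate
7 | (1R,7S)-4,7-dimethylbicyclo[5.1.0]oct-3-en-2-one | CC1=CC(=O)[C@@H]2C[C@]2(C)CC1 | intermediate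
8 | 3-methylbut-1-yne | CC(C)C#C | starting material
9 | cis-fused (3aS,8aS)-6,8a-dimethyl-3-(propan-2-yl)-3a,7,8,8a-tetrahydroazulen-4(1H)-one | CC1=CC(=O)[C@@H]2C(C(C)C)=CC[C@]2(C)CC1 | intermediate
10 | lithium (8aS)-6,8a-dimethyl-3-(propan-2-yl)-1,7,8,8a-tetrahydroazulen-4-olate | CC1=CC(O[Li])=C2C(C(C)C)=CC[C@]2(C)CC1 | intermediate
11 | trans-fused (3aR,8aS)-6,8a-dimethyl-3-(propan-2-yl)-3a,7,8,8a-tetrahydroazulen-4(1H)-one | CC1=CC(=O)[C@H]2C(C(C)C)=CC[C@]2(C)CC1 | intermediate
12 | trans-fused 2,3-epoxy-6,8a-dimethyl-3-(propan-2-yl)-2,3,3a,7,8,8a-hexahydroazulen-4(1H)-one, epoxide oxygen on the face opposite the angular methyl | CC1=CC(=O)[C@H]2[C@]3(C(C)C)O[C@@H]3C[C@]2(C)CC1 | intermediate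
13 | (3S,3aS,4R,8aS)-6,8a-dimethyl-3-(propan-2-yl)-1,2,3,3a,4,7,8,8a-octahydroazulene-3,4-diol (one C4 epimer drawn; the other serves equally) | CC1=C[C@@H](O)[C@H]2[C@@](O)(C(C)C)CC[C@]2(C)CC1 | intermediate
14 | (3S,3aR,8aS)-3-hydroxy-6,8a-dimethyl-3-(propan-2-yl)-2,3,3a,7,8,8a-hexahydroazulen-4(1H)-one | CC1=CC(=O)[C@H]2[C@@](O)(C(C)C)CC[C@]2(C)CC1 | intermediate
15 | trimethyl{[6,8a-dimethyl-3-(propan-2-yl)-3-[(trimethylsilyl)oxy]-1,2,3,3a,8,8a-hexahydroazulen-4-yl]oxy}silane, stereocentres as in 14 | CC1=CC[C@@]2(C)CC[C@](O[Si](C)(C)C)(C(C)C)[C@@H]2C(O[Si](C)(C)C)=C1 | intermediate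
16 | lithium 6,8a-dimethyl-3-(propan-2-yl)-3-[(trimethylsilyl)oxy]-1,2,3,3a,8,8a-hexahydroazulen-4-olate, stereocentres as in 14 | CC1=CC[C@@]2(C)CC[C@](O[Si](C)(C)C)(C(C)C)[C@@H]2C(O[Li])=C1 | intermediate
17 | (3S,3aR,8aR)-6,8a-dimethyl-3-(propan-2-yl)-3-[(trimethylsilyl)oxy]-2,3,3a,5,8,8a-hexahydroazulen-4(1H)-one | CC1=CC[C@@]2(C)CC[C@](O[Si](C)(C)C)(C(C)C)[C@@H]2C(=O)C1 | intermediate
18 | (3S,3aS,4R,8aR)-6,8a-dimethyl-3-(propan-2-yl)-3-[(trimethylsilyl)oxy]-1,2,3,3a,4,5,8,8a-octahydroazulen-4-ol | CC1=CC[C@@]2(C)CC[C@](O[Si](C)(C)C)(C(C)C)[C@@H]2[C@H](O)C1 | intermediate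
19 | 4-acetoxybenzoyl chloride | CC(=O)Oc1ccc(cc1)C(Cl)=O | starting material
20 | (3S,3aS,4R,8aR)-6,8a-dimethyl-3-(propan-2-yl)-3-[(trimethylsilyl)oxy]-1,2,3,3a,4,5,8,8a-octahydroazulen-4-yl 4-(acetyloxy)benzoate | CC1=CC[C@@]2(C)CC[C@](O[Si](C)(C)C)(C(C)C)[C@@H]2[C@H](OC(=O)c2ccc(OC(C)=O)cc2)C1 | intermediate
21 | (3S,3aS,4R,8aR)-3-hydroxy-6,8a-dimethyl-3-(propan-2-yl)-1,2,3,3a,4,5,8,8a-octahydroazulen-4-yl 4-hydroxybenzoate | CC1=CC[C@@]2(C)CC[C@](O)(C(C)C)[C@@H]2[C@H](OC(=O)c2ccc(O)cc2)C1 | target

Total step count: 13. Longest linear sequence: 13 steps (1 to 21; 8 and 19 enter as purchased reagents).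

Steps most likely to fail

Step 5 (proposed new method). The ketyl of the conjugated cyclopropyl ketone may fragment the ring-fusion bond instead of the external cyclopropane bond, or the primary radical may be reduced or abstract hydrogen before it adds to the unactivated alkyne, so that no (3+2) adduct forms. The fallback closes the five-membered ring by known polar chemistry and sets out from 1. IBX dehydrogenation gives 3-methylcyclohepta-2,6-dien-1-one F1. Me2CuLi/TMSCl adds to the unsubstituted enone arm to give the silyl dienol ether [(3,6-dimethylcyclohepta-1,6-dien-1-yl)oxy]trimethylsilane F2, and Saegusa–Ito oxidation with Pd(OAc)2 gives 3,6-dimethylcyclohepta-2,6-dien-1-one F3. Copper-catalysed asymmetric conjugate addition of (4-methylpent-3-en-1-yl)magnesium bromide (Cu(OTf)2, chiral NHC ligand) should set the quaternary centre in (R)-3,6-dimethyl-6-(4-methylpent-3-en-1-yl)cyclohept-2-en-1-one F4. mCPBA epoxidises the electron-rich side-chain alkene to the side-chain epoxide F5, and BF3·OEt2 (Meinwald rearrangement with hydride shift) gives the isopropyl ketone (S)-3,6-dimethyl-6-(4-methyl-3-oxopentyl)cyclohept-2-en-1-one F6. KOH/MeOH aldol condensation closes the five-membered ring as the cross-conjugated dienone 6,8a-dimethyl-3-(propan-2-yl)-2,7,8,8a-tetrahydroazulen-4(1H)-one F7. DMDO should epoxidise the more electron-rich tetrasubstituted enone bond anti to the angular methyl to give the 3,3a-epoxy ketone F8. SmI2/MeOH at −78 °C cleaves the α C–O bond and protonates the samarium enolate at C3a on the face opposite the angular methyl. The sequence comes back to the route at 14.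

Step 6. The trienolate may be protonated on the methyl-bearing face, which returns 9, or at the γ-carbon C2, which conjugates the cyclopentene double bond. The fallback sets out from 9 and puts the tertiary hydroxyl in before the ring-fusion hydrogen. DBU in CH2Cl2 deliberately moves the double bond into conjugation to give the cross-conjugated dienone F7 of the first fallback. DMDO epoxidation to the epoxy ketone F8 and SmI2/MeOH reduction follow as above. This comes back to the route at 14 and bypasses steps 7 to 9.

Step 11. The β,γ-enone may slip back into conjugation before hydride arrives, so that the allylic instead of the homoallylic alcohol forms. The fallback sets out from 15 and stores the dienolate as an enol ester. MeLi followed by Ac2O gives the dienyl acetate 6,8a-dimethyl-3-(propan-2-yl)-3-[(trimethylsilyl)oxy]-1,2,3,3a,8,8a-hexahydroazulen-4-yl acetate F9. NaBH4 in EtOH/THF at 0 °C then releases the dienolate slowly by deacylation in the protic reducing medium, so that each molecule of β,γ-enone should be reduced as it forms (the classical enol-ester route from a conjugated enone to a homoallylic alcohol). This comes back to the route at 18.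

Further compounds
F1 | step 5 | 3-methylcyclohepta-2,6-dien-1-one | CC1=CC(=O)C=CCC1
F2 | step 5 | [(3,6-dimethylcyclohepta-1,6-dien-1-yl)oxy]trimethylsilane | CC1=CC(O[Si](C)(C)C)=CC(C)CC1
F3 | step 5 | 3,6-dimethylcyclohepta-2,6-dien-1-one | CC1=CC(=O)C=C(C)CC1
F4 | step 5 | (R)-3,6-dimethyl-6-(4-methylpent-3-en-1-yl)cyclohept-2-en-1-one | CC1=CC(=O)C[C@](C)(CCC=C(C)C)CC1
F5 | step 5 | 6-[2-(3,3-dimethyloxiran-2-yl)ethyl]-3,6-dimethylcyclohept-2-en-1-one, quaternary centre as in F4, both epoxide epimers | CC1=CC(=O)C[C@](C)(CCC2OC2(C)C)CC1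
F6 | step 5 | (S)-3,6-dimethyl-6-(4-methyl-3-oxopentyl)cyclohept-2-en-1-one | CC1=CC(=O)C[C@](C)(CCC(=O)C(C)C)CC1
F7 | step 5 | 6,8a-dimethyl-3-(propan-2-yl)-2,7,8,8a-tetrahydroazulen-4(1H)-one, quaternary centre as in 11 | CC1=CC(=O)C2=C(C(C)C)CC[C@]2(C)CC1
F8 | step 5 | 3,3a-epoxide of F7 with the oxygen on the face opposite the angular methyl | CC1=CC(=O)[C@@]23O[C@]2(C(C)C)CC[C@]3(C)CC1
F0 | step 6 | none | none
F9 | step 11 | 6,8a-dimethyl-3-(propan-2-yl)-3-[(trimethylsilyl)oxy]-1,2,3,3a,8,8a-hexahydroazulen-4-yl acetate, stereocentres as in 15 | CC1=CC[C@@]2(C)CC[C@](O[Si](C)(C)C)(C(C)C)[C@@H]2C(OC(C)=O)=C1
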